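**Assumption (one line):** cardamonin reacts at C3′, which is equivalent to C5′, so there is no regiochemical issue. The C4 cation of the flavan-4-ol is attacked anti to the 2-phenyl group, which gives the 2,4-trans relationship seen in the target, (2R,4R).

## Retrosynthetic overview
- Disconnect the flavan C4–aryl bond by Friedel–Crafts. This gives the C4 cation of (2R)-7-hydroxy-5,8-dimethoxyflavan-4-ol (9) plus cardamonin (13), a symmetric, phloroglucinol-type nucleophile.
- The C2 stereocentre is set by Ru-catalysed asymmetric transfer hydrogenation with dynamic kinetic resolution of racemic 7-hydroxy-5,8-dimethoxyflavanone (8). The C4 carbinol centre is later destroyed by ionisation.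
- Flavanone 8 comes from oxa-Michael cyclisation of a 2′-hydroxychalcone, which comes from Claisen–Schmidt condensation of 2′-hydroxy-3′,4′,6′-trimethoxyacetophenone. That ketone is made from 1,2,3,5-tetramethoxybenzene by Friedel–Crafts acylation and selective demethylation.
- Order of bond formation: the A-ring ketone, then the pyranone ring, then the C2 stereocentre, and the C4–aryl bond last. Cardamonin is made in two steps from phloroacetophenone.

## Route

**Step 1**
Reactants: 1 (1,2,3,5-tetramethoxybenzene) + 2 (acetic anhydride)
Product: 3 (1-(2,3,4,6-tetramethoxyphenyl)ethan-1-one)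
Conditions: BF3·OEt2, CH2Cl2, 0 °C → rt
Reagents that add atoms: acetic anhydride, CC(=O)OC(C)=O (acetyl group)
Why: Friedel–Crafts acylation of the very electron-rich arene; C4 and C6 are equivalent by symmetry, so only one regioisomer forms.

**Step 2**
Reactants: 3
Product: 4 (1-(2-hydroxy-3,4,6-trimethoxyphenyl)ethan-1-one)
Conditions: BCl3 (1.1 equiv), CH2Cl2, −78 → 0 °C
Reagents that add atoms: none
Why: Carbonyl-directed, chelation-assisted ortho-demethylation (Lewis-acid ether cleavage). The buttressed 2′-OMe, flanked by the 3′-OMe and the acyl group, is cleaved faster than the 6′-OMe.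

**Step 3**
Reactants: 4 + 5 (benzaldehyde)
Product: 6 ((E)-2′-hydroxy-3′,4′,6′-trimethoxychalcone)
Conditions: KOH, EtOH/H2O, rt
Reagents that add atoms: benzaldehyde, O=Cc1ccccc1 (PhCH= unit)
Why: Claisen–Schmidt aldol condensation, which gives the thermodynamic E-enone.

**Step 4**
Reactants: 6
Product: 7 ((±)-5,7,8-trimethoxyflavanone)
Conditions: NaOAc, EtOH, reflux
Reagents that add atoms: none
Why: Intramolecular oxa-Michael addition of the phenol onto the enone (6-endo) closes the pyranone ring. C2 is formed racemic, which is what the later dynamic kinetic resolution needs.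

**Step 5**
Reactants: 7
Product: 8 ((±)-7-hydroxy-5,8-dimethoxyflavanone)
Conditions: NaSEt, DMF, 60 °C; then 1 M HCl
Reagents that add atoms: none
Why: Nucleophilic (SN2) O-demethylation is selective for the 7-OMe, a vinylogous ester para to the ring-locked C4 carbonyl. The 8-OMe is meta and the 5-OMe is more hindered. The acid work-up re-closes any ring-opened chalcone.

**Step 6**
Reactants: 8
Product: 9 ((2R,4R)-5,8-dimethoxy-2-phenylchromane-4,7-diol)
Conditions: RuCl[(R,R)-TsDPEN](p-cymene) (2 mol %), HCO2H/Et3N (5:2), DMF, 40 °C
Reagents that add atoms: none (hydride and proton only)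
Why: Noyori–Ikariya asymmetric transfer hydrogenation with dynamic kinetic resolution. The flavanone C2 epimerises through retro-oxa-Michael ring opening, and the (R,R)-catalyst reduces the 2R enantiomer to the cis-flavan-4-ol, which sets C2 as R. C4 is destroyed in Step 9, so its configuration does not matter.

**Step 7**
Reactants: 10 (2′,4′,6′-trihydroxyacetophenone) + 11 (methyl iodide)
Product: 12 (2′,6′-dihydroxy-4′-methoxyacetophenone)
Conditions: MeI (1.0 equiv), K2CO3, acetone, reflux
Reagents that add atoms: methyl iodide, CI (OCH3 group)
Why: Regioselective O-alkylation of the most acidic phenol, the 4′-OH, which is not held by a hydrogen bond to the carbonyl.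

**Step 8**
Reactants: 12 + 5 (benzaldehyde)
Product: 13 (cardamonin, (E)-2′,6′-dihydroxy-4′-methoxychalcone)
Conditions: 50% aq. KOH, EtOH, rt, 48 h
Reagents that add atoms: benzaldehyde, O=Cc1ccccc1 (PhCH= unit)
Why: Claisen–Schmidt condensation. The hydrogen-bonded 2′,6′-phenoxides survive and the E-enone forms.

**Step 9**
Reactants: 9 + 13 (3 equiv)
Product: 14 (target)
Conditions: Sc(OTf)3 (10 mol %), HFIP/CH2Cl2 (1:4), 0 °C → rt
Reagents that add atoms: none (water is lost)
Why: Acid-promoted ionisation of the benzylic C4–OH, stabilised by the 5-OMe and the 7-OH para to C4a, gives a chromanyl cation, followed by Friedel–Crafts C-arylation by cardamonin. The nucleophile attacks anti to the 2-phenyl group, which sets C4 as R (2,4-trans), and C2 is untouched so it stays R.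

## Compound list
1 | 1,2,3,5-tetramethoxybenzene | COc1cc(OC)c(OC)c(OC)c1 | starting material
2 | acetic anhydride | CC(=O)OC(C)=O | starting material
3 | 1-(2,3,4,6-tetramethoxyphenyl)ethan-1-one | CC(=O)c1c(OC)cc(OC)c(OC)c1OC | intermediate
4 | 1-(2-hydroxy-3,4,6-trimethoxyphenyl)ethan-1-one | CC(=O)c1c(OC)cc(OC)c(OC)c1O | intermediate
5 | benzaldehyde | O=Cc1ccccc1 | starting material
6 | (E)-2′-hydroxy-3′,4′,6′-trimethoxychalcone | O=C(/C=C/c1ccccc1)c1c(OC)cc(OC)c(OC)c1O | intermediate
7 | (±)-5,7,8-trimethoxyflavanone | O=C1CC(c2ccccc2)Oc2c(OC)c(OC)cc(OC)c21 | intermediate (racemic)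
8 | (±)-7-hydroxy-5,8-dimethoxyflavanone | O=C1CC(c2ccccc2)Oc2c(OC)c(O)cc(OC)c21 | intermediate (racemic)
9 | (2R,4R)-5,8-dimethoxy-2-phenylchromane-4,7-diol | O[C@@H]1C[C@H](c2ccccc2)Oc2c(OC)c(O)cc(OC)c21 | intermediate
10 | 2′,4′,6′-trihydroxyacetophenone | CC(=O)c1c(O)cc(O)cc1O | starting material
11 | methyl iodide | CI | starting material
12 | 2′,6′-dihydroxy-4′-methoxyacetophenone | CC(=O)c1c(O)cc(OC)cc1O | intermediate
13 | cardamonin | COc1cc(O)c(C(=O)/C=C/c2ccccc2)c(O)c1 | intermediate
14 | target | COc1cc(O)c(C(=O)/C=C/c2ccccc2)c(O)c1[C@H]1C[C@H](c2ccccc2)Oc2c(OC)c(O)cc(OC)c21 | target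

## Totals
- Total steps: 9.
- Longest linear sequence: 7 steps (Steps 1–6, then Step 9). The cardamonin branch is 2 steps and converges at Step 9.

## Three steps most likely to fail, with fallbacks
1. **Step 5, regioselective 7-O-demethylation.** Thiolate may also cleave the 5-OMe or open the flavanone ring.
   *Fallback (different approach):* start from commercial wogonin (5,7-dihydroxy-8-methoxyflavone). Benzylate 7-OH (BnBr, K2CO3), methylate 5-OH (MeI, K2CO3, DMF), then hydrogenate (H2, Pd/C), which reduces C2=C3 and removes the benzyl group to give 8.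
2. **Step 6, dynamic kinetic resolution.** The flavanone may racemise too slowly under the formate conditions, giving only kinetic resolution with at most 50% yield, or the ee may be low.
   *Fallback (different approach):* reduce 8 with NaBH4 to racemic flavan-4-ol, then resolve it enzymatically (a lipase identified by a screen for the required selectivity, vinyl acetate) to obtain the (2R)-alcohol. Recycle the 2S enantiomer by oxidation back to the flavanone.
3. **Step 9, Friedel–Crafts coupling.** The electron-rich flavan A-ring can self-condense through C6, the 2,4-cis isomer may form, or C2 may epimerise through the cation.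
   *Fallback (different approach):* convert 9 to the enantiopure 4-deoxy flavan (Et3SiH/TFA) and couple it with cardamonin by DDQ-mediated benzylic C–H arylation (cross-dehydrogenative coupling), which avoids the 4-ol cation and its oligomerisation.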